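**Strategy.** The dihydrofuran ring is cut across O1–C2 and C3a–C3. The key step exploits the phenol unit O1–C7a–C3a of the benzene ring as an O,C-dinucleophile and the vicinally oxygenated C2–C3 pair of the dihydrofuran ring as a dielectrophile: in one pot the titanium phenoxide of 4-hydroxy-2,3-dimethoxyacetophenone adds through its only free ortho carbon to (S)-3,3-dimethyloxirane-2-carbaldehyde under Felkin–Anh control (C3a–C3), and the phenoxide then opens the epoxide 5-exo with inversion (O1–C2). The precursor pair thus gives the cis-2,3-disubstituted dihydrobenzofuran with the isopropenyl group masked as a tertiary alcohol; angeloylation and dehydration complete the target.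

Key step: step 6

Remark: gallacetophenone (1), prenol (5) and angelic acid (11) are taken as purchased. The descriptors (2S,3R) of 10 and 12 and (2R,3R) of 13 describe the same spatial arrangement; only the CIP ranking at C2 changes when the 2-hydroxypropan-2-yl group becomes isopropenyl.

**Route**

Step 1
Reactants: 1 1-(2,3,4-trihydroxyphenyl)ethan-1-one (gallacetophenone)
Product: 2 1-[4-(benzyloxy)-2,3-dihydroxyphenyl]ethan-1-one
Conditions: BnBr (1.0 equiv), NaHCO3, DMF, 40 °C
Reagents that add atoms: benzyl bromide, BrCc1ccccc1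
Why: Williamson etherification; the 4-OH, para to the acetyl group, is the most acidic phenol and the only one ionised by hydrogen carbonate, while the 2-OH is held in a hydrogen bond to the carbonyl group, so one equivalent of benzyl bromide should alkylate O4 selectively.

Step 2
Reactants: 2 1-[4-(benzyloxy)-2,3-dihydroxyphenyl]ethan-1-one
Product: 3 1-[4-(benzyloxy)-2,3-dimethoxyphenyl]ethan-1-one
Conditions: MeI (3 equiv), K2CO3, DMF, 50 °C
Reagents that add atoms: iodomethane, CI
Why: Williamson O-methylation of both remaining phenols; K2CO3 in warm DMF with excess MeI is strong enough for the hydrogen-bonded 2-OH but does not enolise the methyl ketone.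

Step 3
Reactants: 3 1-[4-(benzyloxy)-2,3-dimethoxyphenyl]ethan-1-one
Product: 4 1-(4-hydroxy-2,3-dimethoxyphenyl)ethan-1-one
Conditions: H2 (1 atm), 10% Pd/C, EtOAc, 23 °C
Reagents that add atoms: none
Why: Catalytic hydrogenolysis of the benzyl ether at ambient pressure should free the 4-OH without touching the aryl ketone or the methyl ethers.

Step 4
Reactants: 5 3-methylbut-2-en-1-ol (prenol)
Product: 6 [(2R)-3,3-dimethyloxiran-2-yl]methanol
Conditions: Ti(OiPr)4 (5 mol %), D-(−)-diisopropyl tartrate (7 mol %), t-BuOOH, 4 Å MS, CH2Cl2, −20 °C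
Reagents that add atoms: tert-butyl hydroperoxide, CC(C)(C)OO
Why: Sharpless asymmetric epoxidation; with the D-(−)-tartrate ligand the titanium peroxo complex should deliver oxygen to the face of the allylic alcohol that gives the (R)-epoxy alcohol, creating the stereocentre that later becomes C2 (with inversion).

Step 5
Reactants: 6 [(2R)-3,3-dimethyloxiran-2-yl]methanol
Product: 7 (2S)-3,3-dimethyloxirane-2-carbaldehyde
Conditions: TEMPO (10 mol %), PhI(OAc)2, CH2Cl2, 0 → 23 °C
Reagents that add atoms: none
Why: Oxoammonium (TEMPO/PhI(OAc)2) oxidation of the primary alcohol stops at the aldehyde under non-basic conditions that leave the epoxide and its stereocentre intact (R becomes S only through CIP ranking); the volatile aldehyde is washed free of acetic acid and used as a dried solution.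

Step 6
Reactants: 4 1-(4-hydroxy-2,3-dimethoxyphenyl)ethan-1-one; 7 (2S)-3,3-dimethyloxirane-2-carbaldehyde
Product: 10 1-[(2S,3R)-3-hydroxy-2-(2-hydroxypropan-2-yl)-6,7-dimethoxy-2,3-dihydro-1-benzofuran-5-yl]ethan-1-one (cis), via titanium phenoxide 8 (not isolated), via anti-epoxy alcohol 9 (not isolated)
Conditions: 4, Ti(OiPr)4 (1.05 equiv), toluene, 23 °C, i-PrOH removed in vacuo; 7 (1.3 equiv), CH2Cl2, −20 → 0 °C; then K2CO3, MeOH, 23 °C
Reagents that add atoms: none
Why: Ligand exchange gives the aryloxytitanium triisopropoxide 8, whose titanium binds the aldehyde and delivers the only free ortho carbon (C3a, the para position being blocked by the acetyl group) to the carbonyl carbon through a six-membered cyclic transition state, so that C3a–C3 forms and rearomatisation leaves the titanium alkoxide of 9. The closest known reaction type is the ortho-specific hydroxyalkylation (Friedel–Crafts-type aldol) of titanium and magnesium phenoxides with α-oxygenated chiral aldehydes, here followed by the known base-mediated phenoxide opening of an epoxy alcohol. C3 is set by the epoxide stereocentre under Felkin–Anh (non-chelation) control, since the alkoxide-laden, weakly Lewis acidic Ti(OiPr)3 group should not chelate the epoxide oxygen and the arene enters anti to the epoxide C–O bond, which gives the anti adduct with (R)-C3. After the switch to K2CO3/MeOH the freed phenoxide O1 attacks the secondary epoxide carbon from the rear in a 5-exo-tet SN2 ring closure, the only ring formed, so that O1–C2 arises with inversion, C2 becomes (S) and the 2-hydroxypropan-2-yl group ends cis to the C3 hydroxyl. The step needs C- over O-alkylation (secured by the titanium template), Felkin over chelate addition (secured by the isopropoxide ligands and the methyl group cis to the formyl group) and 5-exo over 6-endo opening (secured by closing the ring under basic conditions, where attack at the tertiary carbon is disfavoured).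

Step 7
Reactants: 10 1-[(2S,3R)-3-hydroxy-2-(2-hydroxypropan-2-yl)-6,7-dimethoxy-2,3-dihydro-1-benzofuran-5-yl]ethan-1-one; 11 (2Z)-2-methylbut-2-enoic acid (angelic acid)
Product: 12 (2S,3R)-5-acetyl-2-(2-hydroxypropan-2-yl)-6,7-dimethoxy-2,3-dihydro-1-benzofuran-3-yl (2Z)-2-methylbut-2-enoate
Conditions: 11 (1.5 equiv), 2,4,6-Cl3C6H2COCl, Et3N, toluene, 23 °C; then 10, 80 °C
Reagents that add atoms: none
Why: Yamaguchi esterification through the preformed mixed anhydride should acylate only the secondary benzylic alcohol (the tertiary alcohol is too hindered), and leaving out DMAP avoids the conjugate-addition pathway that isomerises angelates to tiglates; no stereocentre is touched.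

Step 8
Reactants: 12 (2S,3R)-5-acetyl-2-(2-hydroxypropan-2-yl)-6,7-dimethoxy-2,3-dihydro-1-benzofuran-3-yl (2Z)-2-methylbut-2-enoate
Product: 13 (2R,3R)-5-acetyl-6,7-dimethoxy-2-(prop-1-en-2-yl)-2,3-dihydro-1-benzofuran-3-yl (2Z)-2-methylbut-2-enoate
Conditions: SOCl2, pyridine, CH2Cl2, −10 → 0 °C
Reagents that add atoms: none
Why: The tertiary alcohol is converted into its chlorosulfite and eliminated by pyridine in an E2 reaction toward one of the six methyl hydrogens instead of the single hindered C2–H (whose loss would give an enol ether), as in known dehydrations of 2-(2-hydroxypropan-2-yl) cyclic ethers to isopropenyl compounds; the cold, buffered medium should spare the benzylic angelate and the stereocentres are not involved.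

**Compound list**

1 | 1-(2,3,4-trihydroxyphenyl)ethan-1-one (gallacetophenone) | CC(=O)c1ccc(O)c(O)c1O | starting material
2 | 1-[4-(benzyloxy)-2,3-dihydroxyphenyl]ethan-1-one | CC(=O)c1ccc(OCc2ccccc2)c(O)c1O | intermediate
3 | 1-[4-(benzyloxy)-2,3-dimethoxyphenyl]ethan-1-one | CC(=O)c1ccc(OCc2ccccc2)c(OC)c1OC | intermediate
4 | 1-(4-hydroxy-2,3-dimethoxyphenyl)ethan-1-one | CC(=O)c1ccc(O)c(OC)c1OC | intermediate
5 | 3-methylbut-2-en-1-ol (prenol) | CC(C)=CCO | starting material
6 | [(2R)-3,3-dimethyloxiran-2-yl]methanol | OC[C@H]1OC1(C)C | intermediate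
7 | (2S)-3,3-dimethyloxirane-2-carbaldehyde | O=C[C@H]1OC1(C)C | intermediate
8 | (4-acetyl-2,3-dimethoxyphenoxy)tri(propan-2-yloxy)titanium | CC(=O)c1ccc(O[Ti](OC(C)C)(OC(C)C)OC(C)C)c(OC)c1OC | intermediate
9 | 1-{5-[(R)-[(2R)-3,3-dimethyloxiran-2-yl](hydroxy)methyl]-4-hydroxy-2,3-dimethoxyphenyl}ethan-1-one | CC(=O)c1cc([C@@H](O)[C@H]2OC2(C)C)c(O)c(OC)c1OC | intermediate
10 | 1-[(2S,3R)-3-hydroxy-2-(2-hydroxypropan-2-yl)-6,7-dimethoxy-2,3-dihydro-1-benzofuran-5-yl]ethan-1-one | CC(C)(O)[C@H]1Oc2c(cc(C(C)=O)c(OC)c2OC)[C@H]1O | intermediate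
11 | (2Z)-2-methylbut-2-enoic acid (angelic acid) | C/C=C(/C)C(=O)O | starting material
12 | (2S,3R)-5-acetyl-2-(2-hydroxypropan-2-yl)-6,7-dimethoxy-2,3-dihydro-1-benzofuran-3-yl (2Z)-2-methylbut-2-enoate | CC(C)(O)[C@H]1Oc2c(cc(C(C)=O)c(OC)c2OC)[C@H]1OC(=O)/C(C)=C\C | intermediate
13 | (2R,3R)-5-acetyl-6,7-dimethoxy-2-(prop-1-en-2-yl)-2,3-dihydro-1-benzofuran-3-yl (2Z)-2-methylbut-2-enoate | C=C(C)[C@H]1Oc2c(cc(C(C)=O)c(OC)c2OC)[C@H]1OC(=O)/C(C)=C\C | target

**Step count.** Total: 8 steps. Longest linear sequence: 6 steps (1, 2, 3, 6, 7, 8).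

**Steps most likely to fail**

Step 6 (key step).
- What may go wrong: slow C–C bond formation at the acyl-deactivated arene; loss of Felkin–Anh facial selectivity if titanium chelates the epoxide oxygen (which leads to the trans ring); Lewis-acid-induced 6-endo opening or rearrangement of the epoxide before the base is added.
- Fallback (stepwise, known reactions, sets out from 4 and returns at 10): magnesium-mediated ortho-formylation of 4 (MgCl2, Et3N, paraformaldehyde, MeCN, reflux) should give 5-acetyl-2-hydroxy-3,4-dimethoxybenzaldehyde F1. Silylation (TBSCl, imidazole, DMF) gives 5-acetyl-2-[(tert-butyldimethylsilyl)oxy]-3,4-dimethoxybenzaldehyde F2. Aldehyde-selective Nozaki–Hiyama–Kishi addition of 1-bromo-2-methylprop-1-ene (CrCl2, cat. NiCl2, DMF) gives racemic 1-{4-[(tert-butyldimethylsilyl)oxy]-5-(1-hydroxy-3-methylbut-2-en-1-yl)-2,3-dimethoxyphenyl}ethan-1-one F3. Sharpless kinetic resolution (Ti(OiPr)4, D-(−)-diisopropyl tartrate, t-BuOOH 0.6 equiv, 4 Å MS, CH2Cl2, −20 °C) should epoxidise the fast-reacting enantiomer to the erythro epoxy alcohol 1-{4-[(tert-butyldimethylsilyl)oxy]-5-[(R)-[(2R)-3,3-dimethyloxiran-2-yl](hydroxy)methyl]-2,3-dimethoxyphenyl}ethan-1-one F4, which is separated from the unreacted enantiomer. TBAF in THF then removes the silyl group and the phenoxide closes the ring 5-exo with inversion to give 10.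

Step 8 (dehydration).
- What may go wrong: proton loss from C2 instead of a methyl group, or ionisation at the tertiary centre with participation or loss of the neighbouring angelate, which ends in aromatisation to a benzofuran.
- Fallback (dehydration before esterification, sets out from 10 and returns at 13): selective silylation of the secondary alcohol (TESCl, imidazole, CH2Cl2, 0 °C) gives 1-[(2S,3R)-2-(2-hydroxypropan-2-yl)-6,7-dimethoxy-3-[(triethylsilyl)oxy]-2,3-dihydro-1-benzofuran-5-yl]ethan-1-one F5. Syn-elimination with the Burgess reagent (toluene, 50 °C), where no acyloxy group can participate or leave, gives 1-[(2R,3R)-6,7-dimethoxy-2-(prop-1-en-2-yl)-3-[(triethylsilyl)oxy]-2,3-dihydro-1-benzofuran-5-yl]ethan-1-one F6. TBAF/AcOH in THF gives 1-[(2R,3R)-3-hydroxy-6,7-dimethoxy-2-(prop-1-en-2-yl)-2,3-dihydro-1-benzofuran-5-yl]ethan-1-one F7, which is esterified with 11 under the conditions of step 7 to give 13.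

Step 7 (angeloylation).
- What may go wrong: Z to E isomerisation of the angeloyl unit during activation and acyl transfer, and incomplete acylation of the hindered alcohol next to the quaternary carbinol carbon.
- Fallback (the Z-alkene is built after the ester bond, sets out from 10 and returns at 12): coupling of 10 with 2-[bis(2,2,2-trifluoroethoxy)phosphoryl]propanoic acid (EDC·HCl, DMAP, CH2Cl2; no alkene is present to isomerise) gives (2S,3R)-5-acetyl-2-(2-hydroxypropan-2-yl)-6,7-dimethoxy-2,3-dihydro-1-benzofuran-3-yl 2-[bis(2,2,2-trifluoroethoxy)phosphoryl]propanoate F8 as a mixture of epimers at the phosphonate carbon. Still–Gennari olefination with acetaldehyde (KN(SiMe3)2, 18-crown-6, THF, −78 °C) should give the (Z)-enoate 12.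

Further compounds
F1 | step 6 | 5-acetyl-2-hydroxy-3,4-dimethoxybenzaldehyde | CC(=O)c1cc(C=O)c(O)c(OC)c1OC
F2 | step 6 | 5-acetyl-2-[(tert-butyldimethylsilyl)oxy]-3,4-dimethoxybenzaldehyde | CC(=O)c1cc(C=O)c(O[Si](C)(C)C(C)(C)C)c(OC)c1OC
F3 | step 6 | racemic 1-{4-[(tert-butyldimethylsilyl)oxy]-5-(1-hydroxy-3-methylbut-2-en-1-yl)-2,3-dimethoxyphenyl}ethan-1-one | CC(=O)c1cc(C(O)C=C(C)C)c(O[Si](C)(C)C(C)(C)C)c(OC)c1OC
F4 | step 6 | 1-{4-[(tert-butyldimethylsilyl)oxy]-5-[(R)-[(2R)-3,3-dimethyloxiran-2-yl](hydroxy)methyl]-2,3-dimethoxyphenyl}ethan-1-one | CC(=O)c1cc([C@@H](O)[C@H]2OC2(C)C)c(O[Si](C)(C)C(C)(C)C)c(OC)c1OC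
F5 | step 8 | 1-[(2S,3R)-2-(2-hydroxypropan-2-yl)-6,7-dimethoxy-3-[(triethylsilyl)oxy]-2,3-dihydro-1-benzofuran-5-yl]ethan-1-one | CC(C)(O)[C@H]1Oc2c(cc(C(C)=O)c(OC)c2OC)[C@H]1O[Si](CC)(CC)CC
F6 | step 8 | 1-[(2R,3R)-6,7-dimethoxy-2-(prop-1-en-2-yl)-3-[(triethylsilyl)oxy]-2,3-dihydro-1-benzofuran-5-yl]ethan-1-one | C=C(C)[C@H]1Oc2c(cc(C(C)=O)c(OC)c2OC)[C@H]1O[Si](CC)(CC)CC
F7 | step 8 | 1-[(2R,3R)-3-hydroxy-6,7-dimethoxy-2-(prop-1-en-2-yl)-2,3-dihydro-1-benzofuran-5-yl]ethan-1-one | C=C(C)[C@H]1Oc2c(cc(C(C)=O)c(OC)c2OC)[C@H]1O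
F8 | step 7 | (2S,3R)-5-acetyl-2-(2-hydroxypropan-2-yl)-6,7-dimethoxy-2,3-dihydro-1-benzofuran-3-yl 2-[bis(2,2,2-trifluoroethoxy)phosphoryl]propanoate | CC(C)(O)[C@H]1Oc2c(cc(C(C)=O)c(OC)c2OC)[C@H]1OC(=O)C(C)P(=O)(OCC(F)(F)F)OCC(F)(F)F
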